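**Plan**
- Retrosynthesis: the C3 methylene is first given back two ester groups (removable activators). Then the C2–C3 bond of ring C is cut, with one C4–H returned to C2, which opens the flavan to an achiral benzyl aryl ether. That ether is cut at C3=C4 (Knoevenagel) and at O1–CH2 (Williamson).
- Forward: ring A aldehyde 1 is O-benzylated with ring B chloride 2 and condensed with dimethyl malonate. Ring C then closes by a catalytic enantioselective [1,5]-hydride shift/cyclisation, and the two ester groups are taken off C3.
- Enabling feature: in the open precursor the future C2 is a CH2 that is benzylic to ring B and bound to O1, so its C–H is hydridic. It lies 1,5 to C4, and the 8-OMe of ring A, ortho to O1, pushes the benzyloxy arm over C4.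
- Stereochemistry: C2, the only stereocentre, is set in the ring closure by a chiral scandium Lewis acid held on the malonate. C3 stays quaternary until the esters are hydrolysed, so C2 cannot be lost by retro-oxa-Michael opening before then.

Key step: step 3

Assumption: the sense of induction in step 3 cannot be derived from precedent, so the PyBox antipode (both are sold) is fixed by a first assay, and the route is written for the antipode that gives 7.

**Step 1**
Reactants: 1 (2-hydroxy-3,4-dimethoxybenzaldehyde); 2 (3,4,5-trimethoxybenzyl chloride)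
Product: 3 3,4-dimethoxy-2-[(3,4,5-trimethoxybenzyl)oxy]benzaldehyde
Conditions: K2CO3, KI (cat.), DMF, 60 °C
Reagents that add atoms: none
Why: Williamson ether synthesis, in which the phenoxide of 1 (acidified by the ortho formyl group) displaces chloride from the benzylic chloride 2 by SN2 with iodide as nucleophilic catalyst; no stereocentre is formed.

**Step 2**
Reactants: 3 (3,4-dimethoxy-2-[(3,4,5-trimethoxybenzyl)oxy]benzaldehyde); 4 (dimethyl malonate)
Product: 5 dimethyl 2-{3,4-dimethoxy-2-[(3,4,5-trimethoxybenzyl)oxy]benzylidene}malonate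
Conditions: piperidine (cat.), AcOH (cat.), toluene, reflux, Dean–Stark
Reagents that add atoms: none
Why: Knoevenagel condensation under piperidinium acetate catalysis with azeotropic removal of water should drive the electron-rich aldehyde to the alkylidene malonate, which has no E/Z issue because the two esters are the same, and the earlier O-alkylation blocks coumarin formation.

**Step 3**
Reactants: 5 (dimethyl 2-{3,4-dimethoxy-2-[(3,4,5-trimethoxybenzyl)oxy]benzylidene}malonate)
Product: 7 dimethyl (2R)-7,8-dimethoxy-2-(3,4,5-trimethoxyphenyl)chromane-3,3-dicarboxylate, via oxocarbenium malonate zwitterion 6 (not isolated)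
Conditions: Sc(OTf)3 (10 mol %), Ph-PyBox (12 mol %; ligand antipode chosen for the 2R product), 4 Å MS, ClCH2CH2Cl, 60 °C
Reagents that add atoms: none
Why: Proposed new method: the trivalent scandium–PyBox complex chelates the two ester carbonyls of 5 and lowers the LUMO at C4, so that one of the two enantiotopic hydrogens of the O–CH2–aryl group shifts suprafacially as hydride to C4 through a six-membered transition state ([1,5]-hydride shift), which leaves the oxocarbenium ion ArCH=O(+)–Ar' (stabilised by O1 and by the 4-methoxy group of ring B) ion-paired with the scandium-bound malonate carbanion at C3 (6). The carbanion then adds to C2, which forms the C2–C3 bond and closes ring C in a 6-endo-trig closure at the C2=O1 oxocarbenium (enolexo with respect to the malonate). The closest known reaction type is the Lewis-acid-catalysed hydride shift/cyclisation (internal redox, tert-amino-effect type) of ortho-alkylidene-malonate aryl alkyl and aryl benzyl ethers to racemic dihydrobenzopyrans, together with its enantioselective chiral-Lewis-acid and chiral-phosphoric-acid versions on N-benzyl and N,N-dialkyl anilines; the new element is the enantioselective version on an ether donor. C2 is the only stereocentre formed: the ligand shell on scandium decides which enantiotopic C–H is delivered and hence which helical conformer of the zwitterion arises, and closure inside that contact ion pair, faster than rotation about O1–C2, fixes the C2 configuration (R by CIP in 7 only because C3 now outranks the aryl carbon; the spatial arrangement is that of 2S in the target). The step needs chemoselectivity for the C2–H bond and enough reactivity despite the 7-OMe para to C4: C2–H is the only hydridic C–H in 1,5 relation to C4, and the 8-OMe of ring A ortho to O1 buttresses the benzyloxy arm into the conformer that holds it over C4.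

**Step 4**
Reactants: 7 (dimethyl (2R)-7,8-dimethoxy-2-(3,4,5-trimethoxyphenyl)chromane-3,3-dicarboxylate)
Product: 9 (2S)-7,8-dimethoxy-2-(3,4,5-trimethoxyphenyl)chromane-3-carboxylic acid (both C3 epimers), via diacid 8 (not isolated)
Conditions: KOH, EtOH/H2O, reflux; 1 M HCl to pH 2, 0 °C; then toluene, 110 °C
Reagents that add atoms: potassium hydroxide, [K+].[OH-]
Why: Saponification of both methyl esters is safe for C2 because C3 is still quaternary and cannot eliminate O1, and the free malonic acid 8 should then lose CO2 thermally through the cyclic six-membered transition state (malonic acid decarboxylation) under neutral conditions; the new C3 centre forms as a mixture, which does not matter because C3 becomes CH2 in step 5.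

**Step 5**
Reactants: 9 ((2S)-7,8-dimethoxy-2-(3,4,5-trimethoxyphenyl)chromane-3-carboxylic acid)
Product: 11 (2S)-7,8,3',4',5'-pentamethoxyflavan, via Barton ester 10 (not isolated)
Conditions: DCC, 1-hydroxypyridine-2(1H)-thione, DMAP (cat.), CH2Cl2, 0 °C to rt, dark; then t-BuSH, hν (tungsten lamp), rt
Reagents that add atoms: none
Why: Barton reductive decarboxylation, in which the thiohydroxamate ester 10 fragments in a radical chain (thiyl radical adds to C=S, N–O cleavage, loss of CO2) to the secondary C3 radical, which should take hydrogen from t-BuSH faster than it can expel the O1 aryloxyl radical, so that C3 becomes CH2 while C2, which is not part of the radical, keeps its configuration.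

**Compound list**
1 | 2-hydroxy-3,4-dimethoxybenzaldehyde | COc1ccc(C=O)c(O)c1OC | starting material
2 | 3,4,5-trimethoxybenzyl chloride (5-(chloromethyl)-1,2,3-trimethoxybenzene) | COc1cc(CCl)cc(OC)c1OC | starting material
3 | 3,4-dimethoxy-2-[(3,4,5-trimethoxybenzyl)oxy]benzaldehyde | COc1ccc(C=O)c(OCc2cc(OC)c(OC)c(OC)c2)c1OC | intermediate
4 | dimethyl malonate | COC(=O)CC(=O)OC | starting material
5 | dimethyl 2-{3,4-dimethoxy-2-[(3,4,5-trimethoxybenzyl)oxy]benzylidene}malonate | COC(=O)C(=Cc1ccc(OC)c(OC)c1OCc1cc(OC)c(OC)c(OC)c1)C(=O)OC | intermediate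
6 | oxocarbenium malonate zwitterion (C4 is CH2, carbanion at C3, aryl oxocarbenium at C2; drawn without the scandium complex; not isolated) | COC(=O)[C-](C(=O)OC)Cc1ccc(OC)c(OC)c1[O+]=Cc1cc(OC)c(OC)c(OC)c1 | intermediate
7 | dimethyl (2R)-7,8-dimethoxy-2-(3,4,5-trimethoxyphenyl)chromane-3,3-dicarboxylate | COc1cc([C@@H]2C(C(=O)OC)(C(=O)OC)Cc3ccc(OC)c(OC)c3O2)cc(OC)c1OC | intermediate
8 | (2R)-7,8-dimethoxy-2-(3,4,5-trimethoxyphenyl)chromane-3,3-dicarboxylic acid (not isolated) | COc1cc([C@@H]2C(C(=O)O)(C(=O)O)Cc3ccc(OC)c(OC)c3O2)cc(OC)c1OC | intermediate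
9 | (2S)-7,8-dimethoxy-2-(3,4,5-trimethoxyphenyl)chromane-3-carboxylic acid (both C3 epimers) | COc1cc([C@@H]2C(C(=O)O)Cc3ccc(OC)c(OC)c3O2)cc(OC)c1OC | intermediate
10 | 2-thioxopyridin-1(2H)-yl (2S)-7,8-dimethoxy-2-(3,4,5-trimethoxyphenyl)chromane-3-carboxylate (Barton ester; not isolated) | COc1cc([C@@H]2C(C(=O)ON4C=CC=CC4=S)Cc3ccc(OC)c(OC)c3O2)cc(OC)c1OC | intermediate
11 | (2S)-7,8,3',4',5'-pentamethoxyflavan ((2S)-7,8-dimethoxy-2-(3,4,5-trimethoxyphenyl)chromane) | COc1cc([C@@H]2CCc3ccc(OC)c(OC)c3O2)cc(OC)c1OC | target

**Step count**
Total steps: 5. Longest linear sequence: 5 steps (1 → 3 → 5 → 7 → 9 → 11).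

**Steps most likely to fail**

Step 3 (Proposed new method). Three processes may defeat it:
- The hydride transfer may be too slow, because the 7-OMe para to C4 lowers the acceptor strength and an aryl ether oxygen is a weak donor. Lewis-acid ionisation of the trimethoxybenzyl–oxygen bond or hydrolysis of the oxocarbenium ion would then compete.
- The catalyst may discriminate the two enantiotopic C–H bonds poorly.
- The C2 configuration may erode through reversible C2–C3 heterolysis under the Lewis acid.

The fallback uses known chemistry and sets out from 1. Claisen–Schmidt condensation of 1 with 1-(3,4,5-trimethoxyphenyl)ethanone (KOH, EtOH, rt) should give (E)-3-(2-hydroxy-3,4-dimethoxyphenyl)-1-(3,4,5-trimethoxyphenyl)prop-2-en-1-one F1. Hydrogenation of the alkene only (H2 1 atm, 10% Pd/C, EtOAc, rt, stopped after one equivalent) should give 3-(2-hydroxy-3,4-dimethoxyphenyl)-1-(3,4,5-trimethoxyphenyl)propan-1-one F2. Corey–Bakshi–Shibata reduction ((S)-2-methyl-CBS-oxazaborolidine, BH3·SMe2 in excess for the free phenol, THF, 0 °C) should give (1R)-3-(2-hydroxy-3,4-dimethoxyphenyl)-1-(3,4,5-trimethoxyphenyl)propan-1-ol F3. Mitsunobu cyclisation (PPh3, DIAD, THF, 0 °C to rt) should close O1–C2 with inversion and come back to the route at 11.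

Step 5. The C3 radical may open ring C by β-scission of the O1 aryloxyl radical, or the thiohydroxamate ester may rearrange to the 2-pyridyl sulfide when hydrogen transfer is slow. The fallback avoids a free radical at C3 and sets out from 9. Reduction with BH3·THF should give [(2S)-7,8-dimethoxy-2-(3,4,5-trimethoxyphenyl)chroman-3-yl]methanol F6. Dess–Martin oxidation (CH2Cl2, NaHCO3, rt) should give (2S)-7,8-dimethoxy-2-(3,4,5-trimethoxyphenyl)chromane-3-carbaldehyde F7, which is used at once. Tsuji–Wilkinson decarbonylation with stoichiometric RhCl(PPh3)3 (toluene, reflux) should replace the formyl group by hydrogen and come back to the route at 11.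

Step 4. The second, neopentyl-type ester may hydrolyse incompletely. If decarboxylation sets in while the medium is still basic, a C3 enolate could expel the O1 phenoxide (retro-oxa-Michael ring opening) and scramble C2. The fallback replaces hydrolytic by hydrogenolytic ester cleavage and sets out from 3. Knoevenagel condensation with dibenzyl malonate (piperidine, AcOH, toluene, reflux) should give dibenzyl 2-{3,4-dimethoxy-2-[(3,4,5-trimethoxybenzyl)oxy]benzylidene}malonate F4. The conditions of step 3 should give dibenzyl (2R)-7,8-dimethoxy-2-(3,4,5-trimethoxyphenyl)chromane-3,3-dicarboxylate F5. Hydrogenolysis (H2 1 atm, 10% Pd/C, EtOAc, rt, short contact so that the cyclic benzylic C2–O1 bond is spared) should free the diacid without base and come back to the route at 8, which is heated to 9 as in step 4.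

**Further compounds**
F1 | step 3 | (E)-3-(2-hydroxy-3,4-dimethoxyphenyl)-1-(3,4,5-trimethoxyphenyl)prop-2-en-1-one | COc1cc(C(=O)/C=C/c2ccc(OC)c(OC)c2O)cc(OC)c1OC
F2 | step 3 | 3-(2-hydroxy-3,4-dimethoxyphenyl)-1-(3,4,5-trimethoxyphenyl)propan-1-one | COc1cc(C(=O)CCc2ccc(OC)c(OC)c2O)cc(OC)c1OC
F3 | step 3 | (1R)-3-(2-hydroxy-3,4-dimethoxyphenyl)-1-(3,4,5-trimethoxyphenyl)propan-1-ol | COc1cc([C@H](O)CCc2ccc(OC)c(OC)c2O)cc(OC)c1OC
F4 | step 4 | dibenzyl 2-{3,4-dimethoxy-2-[(3,4,5-trimethoxybenzyl)oxy]benzylidene}malonate | O=C(OCc1ccccc1)C(=Cc1ccc(OC)c(OC)c1OCc1cc(OC)c(OC)c(OC)c1)C(=O)OCc1ccccc1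
F5 | step 4 | dibenzyl (2R)-7,8-dimethoxy-2-(3,4,5-trimethoxyphenyl)chromane-3,3-dicarboxylate | COc1cc([C@@H]2C(C(=O)OCc4ccccc4)(C(=O)OCc5ccccc5)Cc3ccc(OC)c(OC)c3O2)cc(OC)c1OC
F6 | step 5 | [(2S)-7,8-dimethoxy-2-(3,4,5-trimethoxyphenyl)chroman-3-yl]methanol (both C3 epimers) | COc1cc([C@@H]2C(CO)Cc3ccc(OC)c(OC)c3O2)cc(OC)c1OC
F7 | step 5 | (2S)-7,8-dimethoxy-2-(3,4,5-trimethoxyphenyl)chromane-3-carbaldehyde (both C3 epimers) | COc1cc([C@@H]2C(C=O)Cc3ccc(OC)c(OC)c3O2)cc(OC)c1OC
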